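**Retrosynthetic overview**
Target 19 is opened at the ring A C–OH bond (from C–B) and at the two ring B C–Br bonds (late bromination ortho and para to the ring B OH).
The strategy rests on ring A: its ether carbon lies between the C–OH carbon and a C–Br carbon, with the second Br para to it, so both Br are meta to the OH and phenol bromination cannot place them.
The CBr–CH–CBr–CH carbons of ring A are therefore C3–C6 of 3,5-dibromo-2-pyrone 3, and its two oxygen-bearing carbons are the alkyne carbons of aryloxyethynyl boronate 12 (one carries OAr, the other boron as latent OH).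
Ring order: ring B comes intact from catechol; ring A is the only ring formed, by pyrone–alkyne [4+2] addition with CO2 loss (step 5); then MOM removal, ring B dibromination and C–B oxidation.

Key step: step 5

Remark: the ring B oxygen is carried as a MOM ether, not a methyl ether, because BBr3 demethylation would also attack the pinacol boronate that must survive until the last step. The target has no stereocenter.

**Route**

Step 1
Reactants: 1 coumalic acid
Product: 3 3,5-dibromo-2H-pyran-2-one, via 5-bromo-2H-pyran-2-one 2 (not isolated)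
Conditions: NBS (2.5 equiv), LiOAc (0.2 equiv), MeCN/H2O, rt
Reagents that add atoms: N-bromosuccinimide, O=C1CCC(=O)N1Br
Why: Hunsdiecker-type bromodecarboxylation of the carboxylate at the enol-ether-like C5, followed by electrophilic bromination at C3 of the 5-bromopyrone so formed, is an established one-pot entry to this pyrone.

Step 2
Reactants: 4 catechol
Product: 5 2-(methoxymethoxy)phenol
Conditions: catechol (3 equiv), MOMCl (1 equiv), i-Pr2NEt (1.1 equiv), MeCN, 0 °C to rt
Reagents that add atoms: chloromethyl methyl ether, COCCl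
Why: Williamson-type O-alkylation of catechol by the reactive alpha-chloro ether, with the diol in excess so that monoalkylation should predominate and unreacted catechol is removed by aqueous washing.

Step 3
Reactants: 5 2-(methoxymethoxy)phenol; 6 trichloroethylene
Product: 7 (E)-1-[(1,2-dichloroethenyl)oxy]-2-(methoxymethoxy)benzene
Conditions: K2CO3 (1.5 equiv), DMF, 70 °C
Reagents that add atoms: none
Why: Base-induced dehydrochlorination of trichloroethylene gives dichloroacetylene in situ and the phenoxide adds to it in anti fashion (vinylic substitution by elimination–addition), the standard preparation of aryl (E)-1,2-dichlorovinyl ethers.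

Step 4
Reactants: 7 (E)-1-[(1,2-dichloroethenyl)oxy]-2-(methoxymethoxy)benzene; 8 2-isopropoxy-4,4,5,5-tetramethyl-1,3,2-dioxaborolane
Product: 12 2-{[2-(methoxymethoxy)phenoxy]ethynyl}-4,4,5,5-tetramethyl-1,3,2-dioxaborolane, via chloroalkynyl ether 9 (not isolated), via lithium aryloxyacetylide 10 (not isolated), via lithium borate complex 11 (not isolated)
Conditions: n-BuLi (2.2 equiv), THF, −78 °C; then 8, −78 °C; then HCl (2 M in Et2O, 1.0 equiv), −78 °C to rt; filtration under Ar, crude used directly
Reagents that add atoms: none
Why: Deprotonation and beta-elimination of LiCl give the chloroalkynyl ether, chlorine–lithium exchange with the second equivalent of n-BuLi gives the lithium aryloxyacetylide (the usual ynol ether synthesis from dichlorovinyl ethers), and borylation with the isopropoxyboronate followed by release from the borate complex with one equivalent of anhydrous HCl is the standard alkynyllithium route to alkynyl pinacol boronates, the MOM acetal being inert to n-BuLi at this temperature.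

Step 5
Reactants: 3 3,5-dibromo-2H-pyran-2-one; 12 2-{[2-(methoxymethoxy)phenoxy]ethynyl}-4,4,5,5-tetramethyl-1,3,2-dioxaborolane
Product: 14 2-{3,5-dibromo-2-[2-(methoxymethoxy)phenoxy]phenyl}-4,4,5,5-tetramethyl-1,3,2-dioxaborolane, via bridged bicyclic lactone 13 (not isolated)
Conditions: 12 (1.5 equiv), anhydrous toluene, 110 °C, sealed tube, Ar
Reagents that add atoms: none
Why: Proposed new method: in push–pull alkyne 12 the oxygen donor and the boron acceptor polarise the triple bond in the same sense, so the boron-bearing carbon is the nucleophilic end and should bond to the electrophilic C6 of the electron-poor diene 3 while the aryloxy carbon bonds to C3, in an asynchronous (possibly stepwise zwitterionic) inverse-demand [4+2] addition. The closest known reaction types are the thermal cycloaddition of 2-pyrones with alkynylboronates to give arylboronates, and the addition of enol ethers to 3,5-dibromo-2-pyrone, which places the oxygen-bearing carbon next to the brominated bridgehead. Ring A is closed by this intermolecular [4+2] addition, which forms the C(OAr)–C3 and C(B)–C6 bonds, and bridged lactone 13 then loses CO2 by retro-[4+2] at the reaction temperature to give the benzene ring directly. No stereocenter survives, since the two bridgehead carbons of racemic 13 become sp2 carbons of ring A. The step needs regioselectivity (aryloxy carbon beside C–Br, boron carbon beside C–H), which the concordant donor/acceptor polarisation of the alkyne toward the C6-electrophilic pyrone should secure. It also needs the alkynyl C–B bond to outlast the heating, which strictly anhydrous conditions serve, and the aryl ynol ether has no beta C–H for retro-ene loss of a ketene.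

Step 6
Reactants: 14 2-{3,5-dibromo-2-[2-(methoxymethoxy)phenoxy]phenyl}-4,4,5,5-tetramethyl-1,3,2-dioxaborolane
Product: 15 2-[2,4-dibromo-6-(4,4,5,5-tetramethyl-1,3,2-dioxaborolan-2-yl)phenoxy]phenol
Conditions: HCl (1.25 M in MeOH), CH2Cl2, 0 °C to rt
Reagents that add atoms: none
Why: Acid-catalysed transacetalisation of the phenolic MOM acetal with methanol is mild enough to spare the aryl pinacol boronate, the aryl bromides and the diaryl ether.

Step 7
Reactants: 15 2-[2,4-dibromo-6-(4,4,5,5-tetramethyl-1,3,2-dioxaborolan-2-yl)phenoxy]phenol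
Product: 17 2,4-dibromo-6-[2,4-dibromo-6-(4,4,5,5-tetramethyl-1,3,2-dioxaborolan-2-yl)phenoxy]phenol, via para-monobromophenol 16 (not isolated)
Conditions: NBS (2.1 equiv), MeCN, 0 °C to rt
Reagents that add atoms: N-bromosuccinimide, O=C1CCC(=O)N1Br
Why: Electrophilic aromatic bromination is directed by the free OH of ring B to its para position and its only free ortho position, whereas ring A carries two bromines and the boronate and has free positions only meta to its ether oxygen, so it should stay untouched.

Step 8
Reactants: 17 2,4-dibromo-6-[2,4-dibromo-6-(4,4,5,5-tetramethyl-1,3,2-dioxaborolan-2-yl)phenoxy]phenol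
Product: 19 3,5-dibromo-2-(3,5-dibromo-2-hydroxyphenoxy)phenol, via aryl borate ester 18 (not isolated)
Conditions: H2O2 (30% aq.), NaOH (aq.), THF, 0 °C to rt
Reagents that add atoms: hydrogen peroxide, OO
Why: Oxidation of the aryl C–B bond by hydroperoxide anion (borate formation, 1,2-shift of the aryl group from boron to oxygen, hydrolysis of the aryl borate) installs the ring A hydroxyl meta to both bromines without touching the diaryl ether or the aryl bromides.

**Compound list**
1 | coumalic acid (2-oxo-2H-pyran-5-carboxylic acid) | OC(=O)C1=COC(=O)C=C1 | starting material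
2 | 5-bromo-2H-pyran-2-one | O=C1C=CC(Br)=CO1 | intermediate (not isolated)
3 | 3,5-dibromo-2H-pyran-2-one | O=C1OC=C(Br)C=C1Br | intermediate
4 | catechol | Oc1ccccc1O | starting material
5 | 2-(methoxymethoxy)phenol | COCOc1ccccc1O | intermediate
6 | trichloroethylene | ClC=C(Cl)Cl | starting material
7 | (E)-1-[(1,2-dichloroethenyl)oxy]-2-(methoxymethoxy)benzene | COCOc1ccccc1O/C(Cl)=C\Cl | intermediate
8 | 2-isopropoxy-4,4,5,5-tetramethyl-1,3,2-dioxaborolane | CC(C)OB1OC(C)(C)C(C)(C)O1 | starting material
9 | 1-[(chloroethynyl)oxy]-2-(methoxymethoxy)benzene | COCOc1ccccc1OC#CCl | intermediate (not isolated)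
10 | lithium {[2-(methoxymethoxy)phenoxy]ethynide} | COCOc1ccccc1OC#C[Li] | intermediate (not isolated)
11 | lithium isopropoxy{[2-(methoxymethoxy)phenoxy]ethynyl}(pinacolato)borate | [Li+].COCOc1ccccc1OC#C[B-]1(OC(C)C)OC(C)(C)C(C)(C)O1 | intermediate (not isolated)
12 | 2-{[2-(methoxymethoxy)phenoxy]ethynyl}-4,4,5,5-tetramethyl-1,3,2-dioxaborolane | COCOc1ccccc1OC#CB1OC(C)(C)C(C)(C)O1 | intermediate
13 | 4,7-dibromo-5-[2-(methoxymethoxy)phenoxy]-6-(4,4,5,5-tetramethyl-1,3,2-dioxaborolan-2-yl)-2-oxabicyclo[2.2.2]octa-5,7-dien-3-one (racemic) | O=C1OC2C(Br)=CC1(Br)C(Oc3ccccc3OCOC)=C2B4OC(C)(C)C(C)(C)O4 | intermediate (not isolated)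
14 | 2-{3,5-dibromo-2-[2-(methoxymethoxy)phenoxy]phenyl}-4,4,5,5-tetramethyl-1,3,2-dioxaborolane | COCOc1ccccc1Oc1c(Br)cc(Br)cc1B1OC(C)(C)C(C)(C)O1 | intermediate
15 | 2-[2,4-dibromo-6-(4,4,5,5-tetramethyl-1,3,2-dioxaborolan-2-yl)phenoxy]phenol | Oc1ccccc1Oc1c(Br)cc(Br)cc1B1OC(C)(C)C(C)(C)O1 | intermediate
16 | 4-bromo-2-[2,4-dibromo-6-(4,4,5,5-tetramethyl-1,3,2-dioxaborolan-2-yl)phenoxy]phenol | Oc1ccc(Br)cc1Oc1c(Br)cc(Br)cc1B1OC(C)(C)C(C)(C)O1 | intermediate (not isolated)
17 | 2,4-dibromo-6-[2,4-dibromo-6-(4,4,5,5-tetramethyl-1,3,2-dioxaborolan-2-yl)phenoxy]phenol | Oc1c(Br)cc(Br)cc1Oc1c(Br)cc(Br)cc1B1OC(C)(C)C(C)(C)O1 | intermediate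
18 | 2-[3,5-dibromo-2-(3,5-dibromo-2-hydroxyphenoxy)phenoxy]-4,4,5,5-tetramethyl-1,3,2-dioxaborolane | Oc1c(Br)cc(Br)cc1Oc1c(Br)cc(Br)cc1OB1OC(C)(C)C(C)(C)O1 | intermediate (not isolated)
19 | 3,5-dibromo-2-(3,5-dibromo-2-hydroxyphenoxy)phenol | Oc1cc(Br)cc(Br)c1Oc1cc(Br)cc(Br)c1O | target

**Step count and risks**
Total steps: 8. Longest linear sequence: 7 (steps 2 to 8, from catechol); step 1 is a one-step side branch that joins at step 5.

Step 5 (key step). What may go wrong: the alkyne may hydrolyse or oligomerise before it adds, the polar addition may stall at an open-chain adduct, or the addition may take the opposite orientation. The fallback uses known chemistry, and a formyl group takes the place of boron as the latent ring A OH. It sets out from 5 and returns to the route at 19.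
- Nucleophilic aromatic substitution of 5 on commercial 3,5-dibromo-2-fluorobenzaldehyde (O=Cc1cc(Br)cc(Br)c1F; K2CO3, DMF, 60 °C) should give 3,5-dibromo-2-[2-(methoxymethoxy)phenoxy]benzaldehyde F1; the fluoride ortho to the formyl group is the only activated leaving group.
- Aqueous HCl in THF removes the MOM group to give 3,5-dibromo-2-(2-hydroxyphenoxy)benzaldehyde F2.
- NBS (2 equiv, MeCN) brominates ring B ortho and para to its OH, ring A being deactivated by the formyl group and two bromines, to give 3,5-dibromo-2-(3,5-dibromo-2-hydroxyphenoxy)benzaldehyde F3.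
- Baeyer–Villiger oxidation (mCPBA, CH2Cl2) with aryl migration gives 3,5-dibromo-2-(3,5-dibromo-2-hydroxyphenoxy)phenyl formate F4, and methanolysis (K2CO3, MeOH) gives 19.

Step 4. What may go wrong: protic cleavage of the alkynyl C–B bond, or addition of HCl across the ynol ether, during the acid release from the borate complex or on handling. The fallback avoids the borate complex and the acid quench. It sets out from 7 and returns at 12.
- The same n-BuLi treatment (2.2 equiv, THF, −78 °C) followed by a methanol quench gives the terminal ynol ether 1-(ethynyloxy)-2-(methoxymethoxy)benzene F5.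
- Catalytic dehydrogenative C–H borylation of the terminal alkyne with pinacolborane ([H]B1OC(C)(C)C(C)(C)O1; Fe(OTf)2 cat., DABCO cat., toluene, heat), a known reaction of terminal alkynes, then gives 12 with dihydrogen as the only by-product.

Step 7. What may go wrong: ipso-bromodeboronation at the ring A C–B bond may compete with bromination of ring B, helped by coordination of the neighbouring phenol to boron. The fallback removes boron before bromination and masks the ring A oxygen as a deactivating ester. It sets out from 14 and returns at 19.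
- Oxidation of 14 (H2O2, aq. NaOH, THF) gives 3,5-dibromo-2-[2-(methoxymethoxy)phenoxy]phenol F6.
- Acylation with pivaloyl chloride (CC(C)(C)C(Cl)=O; Et3N, DMAP cat., CH2Cl2) gives 3,5-dibromo-2-[2-(methoxymethoxy)phenoxy]phenyl pivalate F7.
- TFA in CH2Cl2 with aqueous work-up removes the MOM group to give 3,5-dibromo-2-(2-hydroxyphenoxy)phenyl pivalate F8.
- NBS (2.1 equiv, MeCN) brominates only the free phenol ring to give 3,5-dibromo-2-(3,5-dibromo-2-hydroxyphenoxy)phenyl pivalate F9, and methanolysis (K2CO3, MeOH) gives 19.

**Further compounds**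
F1 | step 5 | 3,5-dibromo-2-[2-(methoxymethoxy)phenoxy]benzaldehyde | COCOc1ccccc1Oc1c(Br)cc(Br)cc1C=O
F2 | step 5 | 3,5-dibromo-2-(2-hydroxyphenoxy)benzaldehyde | Oc1ccccc1Oc1c(Br)cc(Br)cc1C=O
F3 | step 5 | 3,5-dibromo-2-(3,5-dibromo-2-hydroxyphenoxy)benzaldehyde | Oc1c(Br)cc(Br)cc1Oc1c(Br)cc(Br)cc1C=O
F4 | step 5 | 3,5-dibromo-2-(3,5-dibromo-2-hydroxyphenoxy)phenyl formate | Oc1c(Br)cc(Br)cc1Oc1c(Br)cc(Br)cc1OC=O
F5 | step 4 | 1-(ethynyloxy)-2-(methoxymethoxy)benzene | COCOc1ccccc1OC#C
F6 | step 7 | 3,5-dibromo-2-[2-(methoxymethoxy)phenoxy]phenol | COCOc1ccccc1Oc1c(Br)cc(Br)cc1O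
F7 | step 7 | 3,5-dibromo-2-[2-(methoxymethoxy)phenoxy]phenyl pivalate | COCOc1ccccc1Oc1c(Br)cc(Br)cc1OC(=O)C(C)(C)C
F8 | step 7 | 3,5-dibromo-2-(2-hydroxyphenoxy)phenyl pivalate | Oc1ccccc1Oc1c(Br)cc(Br)cc1OC(=O)C(C)(C)C
F9 | step 7 | 3,5-dibromo-2-(3,5-dibromo-2-hydroxyphenoxy)phenyl pivalate | Oc1c(Br)cc(Br)cc1Oc1c(Br)cc(Br)cc1OC(=O)C(C)(C)C
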